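Ring B is traced back to a cyclohexane-1,3-dione: its ether carbon C1' is flanked by the phenol carbon C2' and the formyl-bearing C6', with the methyl carbon C4' opposite, which is the pattern of a 2-aryloxy-5-methylcyclohexane-1,3-dione. A single Michael–Dieckmann annulation of the ring-A-oxy acetoacetate 14 with ethyl crotonate forms C4'–C5' and C1'–C2' and closes ring B, so the crowded diaryl ether oxygen enters earlier as an ordinary alkyl aryl ether. Precursor 14 carries the ring-A carboxyl as the free acid, an enolate-inert carboxylate in the annulation; the symmetrical dione is then differentiated through its mono-enol triflate, formylated and aromatised.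

Key step: step 9

Remark: the stereocentre of the target is read from the SMILES as (1R); the ring-B sp3 centres in 16–23 arise without control, are drawn undefined and vanish by step 14.

Step 1
Reactants: 1 methyl 2,6-dihydroxybenzoate; 2 3-methylbutanoyl chloride
Product: 3 methyl 2,6-dihydroxy-3-(3-methylbutanoyl)benzoate
Conditions: AlCl3 (3 equiv), ClCH2CH2Cl, 0 to 50 °C
Reagents that add atoms: none
Why: Friedel–Crafts acylation, in which both hydroxyls activate C3 (ortho to one, para to the other; C3 and C5 are equivalent) and the ketone formed deactivates the ring against a second acylation.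

Step 2
Reactants: 3 methyl 2,6-dihydroxy-3-(3-methylbutanoyl)benzoate; 4 3-bromoprop-1-ene (allyl bromide)
Product: 5 methyl 2-hydroxy-3-(3-methylbutanoyl)-6-(prop-2-en-1-yloxy)benzoate
Conditions: K2CO3 (1.1 equiv), acetone, 50 °C
Reagents that add atoms: none
Why: Williamson etherification that should touch only the C6 hydroxyl, since the C2 hydroxyl sits between ester and ketone and is held in a strong hydrogen bond to the ketone; the allyl group protects this oxygen and is the latent OCH2CO2H unit.

Step 3
Reactants: 5 methyl 2-hydroxy-3-(3-methylbutanoyl)-6-(prop-2-en-1-yloxy)benzoate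
Product: 6 methyl 2-methoxy-3-(3-methylbutanoyl)-6-(prop-2-en-1-yloxy)benzoate
Conditions: MeI, K2CO3, DMF, 50 °C
Reagents that add atoms: iodomethane, CI
Why: Williamson O-methylation of the remaining chelated phenol, which needs the polar solvent and warming but has no competing nucleophile left.

Step 4
Reactants: 6 methyl 2-methoxy-3-(3-methylbutanoyl)-6-(prop-2-en-1-yloxy)benzoate
Product: 7 methyl 3-[(1R)-1-hydroxy-3-methylbutyl]-2-methoxy-6-(prop-2-en-1-yloxy)benzoate
Conditions: RuCl[(R,R)-TsDPEN](p-cymene) (1 mol%), HCO2H–Et3N (5:2), DMF, 30 °C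
Reagents that add atoms: none
Why: Noyori–Ikariya asymmetric transfer hydrogenation, in which the Ru–H/N–H pair of the (R,R)-catalyst should deliver hydrogen to the Si face of the aryl ketone (aryl group oriented by its CH–π contact with the cymene ligand) and so set the (1R)-carbinol as for simple aryl alkyl ketones, while the isolated alkene and the ester stay untouched.

Step 5
Reactants: 7 methyl 3-[(1R)-1-hydroxy-3-methylbutyl]-2-methoxy-6-(prop-2-en-1-yloxy)benzoate
Product: 8 methyl 2-methoxy-3-[(1R)-1-methoxy-3-methylbutyl]-6-(prop-2-en-1-yloxy)benzoate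
Conditions: NaH, MeI, THF, 0 °C to rt
Reagents that add atoms: iodomethane, CI
Why: Williamson O-methylation of the sodium alkoxide, in which the C–O bond at the stereocentre is not broken, so the (1R) configuration is kept, and the di-ortho-substituted ester offers no acidic hydrogen.

Step 6
Reactants: 8 methyl 2-methoxy-3-[(1R)-1-methoxy-3-methylbutyl]-6-(prop-2-en-1-yloxy)benzoate
Product: 9 2-methoxy-3-[(1R)-1-methoxy-3-methylbutyl]-6-(prop-2-en-1-yloxy)benzoic acid
Conditions: KOH (10 equiv), EtOH–H2O, reflux; then aq. HCl to pH 3, 0 °C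
Reagents that add atoms: potassium hydroxide, [K+].[OH-]
Why: Saponification of the hindered 2,6-dialkoxybenzoate under forcing conditions, tolerated here because the molecule holds only ethers and no phenoxide para to the benzylic ether.

Step 7
Reactants: 9 2-methoxy-3-[(1R)-1-methoxy-3-methylbutyl]-6-(prop-2-en-1-yloxy)benzoic acid
Product: 11 6-(carboxymethoxy)-2-methoxy-3-[(1R)-1-methoxy-3-methylbutyl]benzoic acid, via aryloxyacetaldehyde 10 (not isolated)
Conditions: O3, CH2Cl2–MeOH, −78 °C; Me2S, −78 °C to rt; then NaClO2, NaH2PO4, 2-methyl-2-butene, t-BuOH–H2O, rt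
Reagents that add atoms: ozone, [O-][O+]=O; sodium chlorite, [Na+].[O-]Cl=O
Why: Ozonolysis with reductive work-up followed by Pinnick oxidation turns the allyl ether into the aryloxyacetic acid, the terminal alkene reacting with ozone far faster than the carboxyl-deactivated arene and the buffered chlorite step sparing the benzylic ether.

Step 8
Reactants: 11 6-(carboxymethoxy)-2-methoxy-3-[(1R)-1-methoxy-3-methylbutyl]benzoic acid; 12 potassium ethyl malonate
Product: 14 6-(4-ethoxy-2,4-dioxobutoxy)-2-methoxy-3-[(1R)-1-methoxy-3-methylbutyl]benzoic acid (the ethyl 4-aryloxy-3-oxobutanoate with free ring-A carboxyl), via acyl imidazolide 13 (not isolated)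
Conditions: CDI (1.05 equiv), THF, rt; then 12, MgCl2, Et3N, MeCN, rt to 40 °C; aq. HCl to pH 3, 0 °C
Reagents that add atoms: none
Why: Masamune–Brooks β-keto ester synthesis, in which acyl transfer from CDI settles on the unhindered aryloxyacetic carboxyl (the di-ortho-substituted benzoic acid stays as carboxylate) and the magnesium enolate of 12 is C-acylated and loses CO2, so the α-aryloxy ketone is never exposed to base next to a ring-A ester that could close to a benzofuranone.

Step 9
Reactants: 14 6-(4-ethoxy-2,4-dioxobutoxy)-2-methoxy-3-[(1R)-1-methoxy-3-methylbutyl]benzoic acid; 15 ethyl (E)-but-2-enoate (ethyl crotonate)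
Product: 17 6-{[3-(ethoxycarbonyl)-4-methyl-2,6-dioxocyclohexyl]oxy}-2-methoxy-3-[(1R)-1-methoxy-3-methylbutyl]benzoic acid (enol and epimer mixture), via Michael adduct 16 (not isolated)
Conditions: NaOEt (2.2 equiv), EtOH, reflux; then aq. HCl to pH 3, 0 °C
Reagents that add atoms: none
Why: Ethoxide turns 14 into its carboxylate–enolate dianion, whose acetoacetate C2 adds to the β-carbon of 15 (Michael addition, forming C4'–C5'); after proton transfer the ArO–CH enolate attacks the crotonate-derived ester and expels ethoxide (Dieckmann condensation, forming C1'–C2'), and the stable dione enolate drives the sequence forward. The closest known reaction type is the acetoacetate–crotonate Michael–Dieckmann synthesis of 5-methylcyclohexane-1,3-diones. Ring B closes in a 6-(enolendo)-exo-trig mode. The sp3 centres created at C1', C4' and C5' are not controlled and need no control, because C1' is enolised, C5' loses its carboxyl in step 10 and C4' becomes aromatic in step 14. The step needs chemoselectivity between acyl acceptors: the only ester that the ArO–CH enolate can reach through a six-membered transition state is the crotonate-derived one, and the ring-A carboxyl, present as an anionic carboxylate, cannot be attacked, which excludes the five-membered closure to a benzofuranone that an ortho ester would allow. The ring-A benzylic ether has no acidic hydrogen and no para phenoxide under these conditions, so the (1R) centre is safe.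

Step 10
Reactants: 17 6-{[3-(ethoxycarbonyl)-4-methyl-2,6-dioxocyclohexyl]oxy}-2-methoxy-3-[(1R)-1-methoxy-3-methylbutyl]benzoic acid
Product: 19 2-methoxy-3-[(1R)-1-methoxy-3-methylbutyl]-6-[(4-methyl-2,6-dioxocyclohexyl)oxy]benzoic acid, via keto acid 18 (not isolated)
Conditions: 1 M aq. NaOH, EtOH, 50 °C; then aq. HCl to pH 3, 40 °C
Reagents that add atoms: none
Why: Saponification of the β-keto ester and decarboxylation of the resulting β-keto acid on mild acidification, which removes the C5' carboxyl and leaves the mirror-symmetric 2-aryloxy-5-methyl-1,3-dione.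

Step 11
Reactants: 19 2-methoxy-3-[(1R)-1-methoxy-3-methylbutyl]-6-[(4-methyl-2,6-dioxocyclohexyl)oxy]benzoic acid
Product: 21 2-(trimethylsilyl)ethyl 2-methoxy-3-[(1R)-1-methoxy-3-methylbutyl]-6-[(4-methyl-2,6-dioxocyclohexyl)oxy]benzoate, via bis-silylethyl enol ether 20 (not isolated)
Conditions: Me3SiCH2CH2OH (2.5 equiv), PPh3, DIAD, THF, 0 °C to rt; then 1 M HCl, THF, rt
Reagents that add atoms: 2-(trimethylsilyl)ethanol, C[Si](C)(C)CCO; water, O
Why: Mitsunobu alkylation converts both acidic groups (carboxylic acid to ester, dione to its enol ether) and dilute acid then hydrolyses only the vinylogous ester, so the carboxyl is masked before triflation, where a free acid would be activated and lactonise onto the enol.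

Step 12
Reactants: 21 2-(trimethylsilyl)ethyl 2-methoxy-3-[(1R)-1-methoxy-3-methylbutyl]-6-[(4-methyl-2,6-dioxocyclohexyl)oxy]benzoate
Product: 22 2-(trimethylsilyl)ethyl 2-methoxy-3-[(1R)-1-methoxy-3-methylbutyl]-6-({4-methyl-6-oxo-2-[(trifluoromethanesulfonyl)oxy]cyclohex-1-en-1-yl}oxy)benzoate (epimers at the methyl-bearing ring carbon)
Conditions: Tf2O (1.2 equiv), pyridine, CH2Cl2, −78 to 0 °C
Reagents that add atoms: trifluoromethanesulfonic anhydride, O=S(=O)(OS(=O)(=O)C(F)(F)F)C(F)(F)F
Why: Enol triflation of a cyclic 1,3-dione, in which the two carbonyls are equivalent by symmetry, so a single constitutional monotriflate should form and no second acidic site remains.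

Step 13
Reactants: 22 the enol triflate of step 12
Product: 23 2-(trimethylsilyl)ethyl 6-[(2-formyl-4-methyl-6-oxocyclohex-1-en-1-yl)oxy]-2-methoxy-3-[(1R)-1-methoxy-3-methylbutyl]benzoate (epimers at the methyl-bearing ring carbon)
Conditions: Pd(OAc)2 (5 mol%), dppp (5 mol%), CO (1 atm), Et3SiH, Et3N, DMF, 70 °C
Reagents that add atoms: carbon monoxide, [C-]#[O+]
Why: Palladium-catalysed reductive carbonylation (formylation) of an enol triflate, in which zerovalent palladium inserts into the C–OTf bond, CO insertion gives the acylpalladium species and Si–H transfer releases the enal at C6'.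

Step 14
Reactants: 23 the keto enal of step 13
Product: 24 2-(trimethylsilyl)ethyl 6-(2-formyl-6-hydroxy-4-methylphenoxy)-2-methoxy-3-[(1R)-1-methoxy-3-methylbutyl]benzoate
Conditions: Pd(O2CCF3)2 (5 mol%), 2-(dimethylamino)pyridine (10 mol%), TsOH (20 mol%), O2 (1 atm), DMSO, 80 °C
Reagents that add atoms: none
Why: Palladium-catalysed aerobic dehydrogenation of a cyclohexenone to a phenol, in which a divalent palladium enolate at C3' undergoes β-hydride elimination from C4' and the dienone tautomerises, erasing the last ring-B sp3 centre so that both epimers converge.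

Step 15
Reactants: 24 2-(trimethylsilyl)ethyl 6-(2-formyl-6-hydroxy-4-methylphenoxy)-2-methoxy-3-[(1R)-1-methoxy-3-methylbutyl]benzoate
Product: 25 6-(2-formyl-6-hydroxy-4-methylphenoxy)-2-methoxy-3-[(1R)-1-methoxy-3-methylbutyl]benzoic acid (target)
Conditions: Bu4NF (3 equiv), THF, rt; then aq. HCl to pH 3, 0 °C
Reagents that add atoms: none
Why: Fluoride attacks silicon and the 2-(trimethylsilyl)ethyl ester fragments to ethene, Me3SiF and the carboxylate (β-elimination), a cleavage that does not depend on access to the hindered carbonyl and leaves aldehyde, phenol and the benzylic ether alone.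

Compound list
1 | methyl 2,6-dihydroxybenzoate | COC(=O)c1c(O)cccc1O | starting material
2 | 3-methylbutanoyl chloride | CC(C)CC(=O)Cl | starting material
3 | methyl 2,6-dihydroxy-3-(3-methylbutanoyl)benzoate | COC(=O)c1c(O)ccc(C(=O)CC(C)C)c1O | intermediate
4 | 3-bromoprop-1-ene (allyl bromide) | C=CCBr | starting material
5 | methyl 2-hydroxy-3-(3-methylbutanoyl)-6-(prop-2-en-1-yloxy)benzoate | COC(=O)c1c(OCC=C)ccc(C(=O)CC(C)C)c1O | intermediate
6 | methyl 2-methoxy-3-(3-methylbutanoyl)-6-(prop-2-en-1-yloxy)benzoate | COC(=O)c1c(OCC=C)ccc(C(=O)CC(C)C)c1OC | intermediate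
7 | methyl 3-[(1R)-1-hydroxy-3-methylbutyl]-2-methoxy-6-(prop-2-en-1-yloxy)benzoate | COc1c([C@@H](CC(C)C)O)ccc(OCC=C)c1C(=O)OC | intermediate
8 | methyl 2-methoxy-3-[(1R)-1-methoxy-3-methylbutyl]-6-(prop-2-en-1-yloxy)benzoate | COc1c([C@@H](CC(C)C)OC)ccc(OCC=C)c1C(=O)OC | intermediate
9 | 2-methoxy-3-[(1R)-1-methoxy-3-methylbutyl]-6-(prop-2-en-1-yloxy)benzoic acid | COc1c([C@@H](CC(C)C)OC)ccc(OCC=C)c1C(=O)O | intermediate
10 | 2-methoxy-3-[(1R)-1-methoxy-3-methylbutyl]-6-(2-oxoethoxy)benzoic acid | COc1c([C@@H](CC(C)C)OC)ccc(OCC=O)c1C(=O)O | intermediate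
11 | 6-(carboxymethoxy)-2-methoxy-3-[(1R)-1-methoxy-3-methylbutyl]benzoic acid | COc1c([C@@H](CC(C)C)OC)ccc(OCC(=O)O)c1C(=O)O | intermediate
12 | potassium ethyl malonate | CCOC(=O)CC(=O)[O-].[K+] | starting material
13 | 6-[2-(imidazol-1-yl)-2-oxoethoxy]-2-methoxy-3-[(1R)-1-methoxy-3-methylbutyl]benzoic acid | COc1c([C@@H](CC(C)C)OC)ccc(OCC(=O)n2ccnc2)c1C(=O)O | intermediate
14 | 6-(4-ethoxy-2,4-dioxobutoxy)-2-methoxy-3-[(1R)-1-methoxy-3-methylbutyl]benzoic acid | COc1c([C@@H](CC(C)C)OC)ccc(OCC(=O)CC(=O)OCC)c1C(=O)O | intermediate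
15 | ethyl (E)-but-2-enoate | C/C=C/C(=O)OCC | starting material
16 | diethyl 2-{[2-carboxy-3-methoxy-4-[(1R)-1-methoxy-3-methylbutyl]phenoxy]acetyl}-3-methylpentanedioate | COc1c([C@@H](CC(C)C)OC)ccc(OCC(=O)C(C(=O)OCC)C(C)CC(=O)OCC)c1C(=O)O | intermediate
17 | 6-{[3-(ethoxycarbonyl)-4-methyl-2,6-dioxocyclohexyl]oxy}-2-methoxy-3-[(1R)-1-methoxy-3-methylbutyl]benzoic acid | COc1c([C@@H](CC(C)C)OC)ccc(OC2C(=O)CC(C)C(C(=O)OCC)C2=O)c1C(=O)O | intermediate
18 | 6-[(3-carboxy-4-methyl-2,6-dioxocyclohexyl)oxy]-2-methoxy-3-[(1R)-1-methoxy-3-methylbutyl]benzoic acid | COc1c([C@@H](CC(C)C)OC)ccc(OC2C(=O)CC(C)C(C(=O)O)C2=O)c1C(=O)O | intermediate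
19 | 2-methoxy-3-[(1R)-1-methoxy-3-methylbutyl]-6-[(4-methyl-2,6-dioxocyclohexyl)oxy]benzoic acid | COc1c([C@@H](CC(C)C)OC)ccc(OC2C(=O)CC(C)CC2=O)c1C(=O)O | intermediate
20 | 2-(trimethylsilyl)ethyl 2-methoxy-3-[(1R)-1-methoxy-3-methylbutyl]-6-({4-methyl-6-oxo-2-[2-(trimethylsilyl)ethoxy]cyclohex-1-en-1-yl}oxy)benzoate | COc1c([C@@H](CC(C)C)OC)ccc(OC2=C(OCC[Si](C)(C)C)CC(C)CC2=O)c1C(=O)OCC[Si](C)(C)C | intermediate
21 | 2-(trimethylsilyl)ethyl 2-methoxy-3-[(1R)-1-methoxy-3-methylbutyl]-6-[(4-methyl-2,6-dioxocyclohexyl)oxy]benzoate | COc1c([C@@H](CC(C)C)OC)ccc(OC2C(=O)CC(C)CC2=O)c1C(=O)OCC[Si](C)(C)C | intermediate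
22 | 2-(trimethylsilyl)ethyl 2-methoxy-3-[(1R)-1-methoxy-3-methylbutyl]-6-({4-methyl-6-oxo-2-[(trifluoromethanesulfonyl)oxy]cyclohex-1-en-1-yl}oxy)benzoate | COc1c([C@@H](CC(C)C)OC)ccc(OC2=C(OS(=O)(=O)C(F)(F)F)CC(C)CC2=O)c1C(=O)OCC[Si](C)(C)C | intermediate
23 | 2-(trimethylsilyl)ethyl 6-[(2-formyl-4-methyl-6-oxocyclohex-1-en-1-yl)oxy]-2-methoxy-3-[(1R)-1-methoxy-3-methylbutyl]benzoate | COc1c([C@@H](CC(C)C)OC)ccc(OC2=C(C=O)CC(C)CC2=O)c1C(=O)OCC[Si](C)(C)C | intermediate
24 | 2-(trimethylsilyl)ethyl 6-(2-formyl-6-hydroxy-4-methylphenoxy)-2-methoxy-3-[(1R)-1-methoxy-3-methylbutyl]benzoate | COc1c([C@@H](CC(C)C)OC)ccc(Oc2c(O)cc(C)cc2C=O)c1C(=O)OCC[Si](C)(C)C | intermediate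
25 | 6-(2-formyl-6-hydroxy-4-methylphenoxy)-2-methoxy-3-[(1R)-1-methoxy-3-methylbutyl]benzoic acid | COc1c([C@@H](CC(C)C)OC)ccc(Oc2c(O)cc(C)cc2C=O)c1C(=O)O | target

Total step count: 15. Longest linear sequence: 15 steps (1 to 25).

Steps most likely to fail

Step 13 (formylation). Hydride may reach the alkenylpalladium intermediate before CO has inserted, so that the triflate is lost without a formyl group, and the silane–palladium pair may reduce the enone in a conjugate sense. The fallback sets out from 22 and comes back at 23. Stille coupling of 22 with tributyl(vinyl)stannane (Pd(PPh3)4, LiCl, THF, 65 °C) should give 2-(trimethylsilyl)ethyl 6-[(2-ethenyl-4-methyl-6-oxocyclohex-1-en-1-yl)oxy]-2-methoxy-3-[(1R)-1-methoxy-3-methylbutyl]benzoate F1. Lemieux–Johnson cleavage of its terminal alkene (OsO4 cat., NaIO4, 2,6-lutidine, dioxane–H2O) should then deliver 23, since the tetrasubstituted, electron-poor ring alkene is expected to react much more slowly with OsO4.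

Step 14 (aromatisation). The aldehyde may be oxidised or decarbonylated under the aerobic palladium conditions, or the catalyst may be deactivated before dehydrogenation is complete. The fallback sets out from 23 and comes back at 24. Acid-mediated α-selenenylation of the ketone with PhSeCl (EtOAc, rt) should give 2-(trimethylsilyl)ethyl 6-{[2-formyl-4-methyl-6-oxo-5-(phenylselanyl)cyclohex-1-en-1-yl]oxy}-2-methoxy-3-[(1R)-1-methoxy-3-methylbutyl]benzoate F2. Oxidation with NaIO4 (THF–H2O, 0 °C to rt) should then trigger syn-elimination of the selenoxide, and the dienone formed tautomerises to 24 without any palladium or oxygen.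

Step 9 (key step). Retro-Claisen cleavage of the α-aryloxy ketone by ethoxide, or a slow Michael addition of the hindered dianion, may consume 14 before the ring has closed. The fallback sets out from 9 and comes back at 21, building the aryloxy dione by O–H insertion instead of annulation.
- Mitsunobu esterification of 9 with 2-(trimethylsilyl)ethanol (PPh3, DIAD, THF) should give 2-(trimethylsilyl)ethyl 2-methoxy-3-[(1R)-1-methoxy-3-methylbutyl]-6-(prop-2-en-1-yloxy)benzoate F3.
- Allyl transfer to morpholine (Pd(PPh3)4, THF, rt) should free the phenol 2-(trimethylsilyl)ethyl 6-hydroxy-2-methoxy-3-[(1R)-1-methoxy-3-methylbutyl]benzoate F4.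
- Diazo transfer to commercial 5-methylcyclohexane-1,3-dione (4-acetamidobenzenesulfonyl azide, Et3N, MeCN) should give 2-diazo-5-methylcyclohexane-1,3-dione F5.
- Insertion of the rhodium carbenoid from F5 into the O–H bond of F4 (Rh2(OAc)4, benzene, 80 °C) should give 21 directly.

Further compounds
F1 | step 13 | 2-(trimethylsilyl)ethyl 6-[(2-ethenyl-4-methyl-6-oxocyclohex-1-en-1-yl)oxy]-2-methoxy-3-[(1R)-1-methoxy-3-methylbutyl]benzoate | COc1c([C@@H](CC(C)C)OC)ccc(OC2=C(C=C)CC(C)CC2=O)c1C(=O)OCC[Si](C)(C)C
F2 | step 14 | 2-(trimethylsilyl)ethyl 6-{[2-formyl-4-methyl-6-oxo-5-(phenylselanyl)cyclohex-1-en-1-yl]oxy}-2-methoxy-3-[(1R)-1-methoxy-3-methylbutyl]benzoate | COc1c([C@@H](CC(C)C)OC)ccc(OC2=C(C=O)CC(C)C([Se]c3ccccc3)C2=O)c1C(=O)OCC[Si](C)(C)C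
F3 | step 9 | 2-(trimethylsilyl)ethyl 2-methoxy-3-[(1R)-1-methoxy-3-methylbutyl]-6-(prop-2-en-1-yloxy)benzoate | COc1c([C@@H](CC(C)C)OC)ccc(OCC=C)c1C(=O)OCC[Si](C)(C)C
F4 | step 9 | 2-(trimethylsilyl)ethyl 6-hydroxy-2-methoxy-3-[(1R)-1-methoxy-3-methylbutyl]benzoate | COc1c([C@@H](CC(C)C)OC)ccc(O)c1C(=O)OCC[Si](C)(C)C
F5 | step 9 | 2-diazo-5-methylcyclohexane-1,3-dione | CC1CC(=O)C(=[N+]=[N-])C(=O)C1
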